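At early times the beta flask says little: after 40.0 min its product reads 3%, against a scatter of 1.5 percentage points.

in all of them: substrate 1.5 M
- beta: precatalyst 0.2 mol%; the very flask that is asked about, followed so far
- delta: precatalyst 0.1 mol%; run made earlier
- flask: precatalyst 0.2 mol%

beta run (percent of the substrate charged)

| time / min | product / % | substrate / % |
|---|---|---|
| 3.00 | 0 | 101 |
| 6.00 | 0 | 101 |
| 10.0 | 2 | 100 |
| 20.0 | 0 | 99 |
| 40.0 | 3 | 99 |

delta run (percent of the substrate charged)

| time / h | product / % | substrate / % |
|---|---|---|
| 1.00 | 5 | 100 |
| 2.50 | 10 | 89 |
| 3.00 | 14 | 84 |
| 5.00 | 32 | 68 |
| 6.00 | 45 | 59 |

(scatter of a reading: 1.5 percentage points)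

But the delta run bends upward: between 2.50 h and 6.00 h time grows by a factor 2.40 and product by 4.50. So turnover seems to wait for catalyst released slowly from precatalyst, an induction period. While little precatalyst has passed over, [catalyst] rises with charge and with time, so with turnover first order in [substrate] and in [catalyst], the logarithm of the substrate fraction left falls in proportion to charge times time squared. A fixed conversion then comes earlier by the square root of the factor on the charge, and at that point [substrate] is unchanged while [catalyst] is higher by that same root. My reckoning therefore takes the root factor, the square root of the factor on the charge, as the zero of the scale for the rate at fixed conversion: 1.41 for a doubled charge and 3.16 for 2 mol%.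

- factor on the rate of making product when 10% of the substrate are converted if precatalyst is charged twice over
- factor on the rate when 10% of the substrate are converted if precatalyst is charged at 2 mol% instead

The forecast gives 1.44 (1.35 to 1.6) and 3.3 (2.9 to 4.2), above these roots: “slight precatalyst depletion nudges both factors upward”.

The flask gives 1.44 and 3.28.

    substrate + catalyst → catalyst + product (k = 0.0730 L mol⁻¹ s⁻¹)
    precatalyst → catalyst (k = 2.50 × 10⁻⁵ s⁻¹)

At 1.77 h, when 10% of the substrate is converted in this flask, 14.7% of the catalyst charged stands as catalyst, and the doubling factor is 1.02 times the root factor. Multiplied by the root factor, that time gives an estimate of 2.50 h for the lower charge of the delta run, and at 2.50 h the delta run read 10% product and 89% substrate.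

The earlier runs and the new flask stem from a simulated flask with made-up constants; noise was put on by code.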